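(The earlier runs and the new flask are calculated for an exercise, and the scatter is random.)

I started from a leftover: the free nucleophile at the end of each flask, which I meant to watch. Electrophile and nucleophile give target and acid set free, and the acid binds nucleophile as protonated nucleophile. Electrophile also meets target (side product) and protic impurity (quenched substrate), while target alone goes on to over-reaction product.

the same everywhere: electrophile 0.80 M
- Tuesday's: nucleophile 0.72 M; protic impurity 0.16 M; run made earlier
- ochre: nucleophile 0.720 M; protic impurity 0.240 M; time 10 d
- grey: nucleophile 1.40 M; protic impurity 0.240 M; time 10 d
- green: nucleophile 2.90 M; protic impurity 0.240 M; time 10 d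

- Tuesday's (time / h: electrophile / %, target / %): 4.00: 94.5, 3.9; 12.0: 84.8, 6.6; 20.0: 77.4, 10.2; 30.0: 69.4, 9.3; 50.0: 57.5, 7.5

(scatter of a reading: 0.5 percentage points)

- percentages count the electrophile that a species holds: one side product counts as two
- the numbers in the tables scatter by 0.5 percentage points (one standard deviation)
- steps thought possible: electrophile + nucleophile -> acid set free + target; nucleophile + acid set free <-> protonated nucleophile; electrophile + target -> side product; electrophile + protic impurity -> quenched substrate; target -> over-reaction product
- no earlier run changes the charge of protic impurity; that part of a forecast is a guess

* part of the electrophile that has reacted at the end, ochre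
* part of the electrophile that has reacted at the end, grey
* part of the electrophile that has reacted at the end, green
* what raising the concentration of nucleophile from its lowest to its highest value here does to the part of the electrophile that has reacted (changes below 5 percentage points count as none) (it rises / it falls / no change)

In Tuesday's run the electrophile's fractional loss fell from 0.0141 h⁻¹ at the start to 0.00941 h⁻¹ late, so a partner was running down, and I took it to be [nucleophile].

My first estimate was one nucleophile per target, which let ochre consume 90.0 % of its electrophile. But the acid set free takes a second nucleophile, so I defined the nucleophile reach, the electrophile charged that the nucleophile can carry at two nucleophile to a target, as 45.0 % for ochre. Protic impurity adds up to 30.0 %, making 75.0 %.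

Was ten days enough? The early rate gave a half-life of 49.0 h, shorter than 10 d, but that rate falls as the partners thin, so I took the sum as an estimate of ochre at the end, not as a stop. Against it, side product takes extra electrophile without extra nucleophile, while nucleophile and impurity may not be used up in time. These errors pull opposite ways, so I kept the figure.

In grey the reach is 87.5 % and in green 181 %, so in both the sum with the impurity passes the electrophile charged, and I turned to the clock. Could green still fall short? Early target was 70.9 % of the electrophile lost, a reading that gives k ≈ 0.0139 M⁻¹ h⁻¹. Taking [nucleophile] as low as 1.30 M, I treated green as pseudo-first-order at 0.0181 h⁻¹, which gives an estimate of 98.7 % reacted. Grey I expected to be somewhat short of complete, its tail slowed by thin nucleophile.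

The forecast said 76 %, 93 % and 99.7 %, and on the trend it rises, reckoning that “the freed acid ties up a second one”.

The flasks gave 76.5 % for ochre, 95.1 % for grey and 99.9 % for green; on the trend, it rises, by 23 percentage points, and the difference in [nucleophile] is the main reason.

    electrophile + nucleophile → acid set free + target (k = 2.40 × 10⁻⁴ M⁻¹ min⁻¹)
    nucleophile + acid set free ⇌ protonated nucleophile, settled at all times (K = 820 M⁻¹)
    electrophile + target → side product (k = 4.50 × 10⁻⁴ M⁻¹ min⁻¹)
    electrophile + protic impurity → quenched substrate (k = 3.80 × 10⁻⁴ M⁻¹ min⁻¹)
    target → over-reaction product (k = 4.90 × 10⁻⁴ min⁻¹)

Ochre ended with 10.5 % of its nucleophile free, and at two per target the spent part accounts for 40.3 % of the electrophile, inside its reach of 45.0 %. Ochre had not stopped: at ten times the time it reaches 89.8 %. The binding is part of the reason: without it, ochre reaches 89.0 % instead of 76.5 %. The neighbour of ochre charged with 1.2 M of nucleophile has a reach of 75.0 %, which with the impurity exceeds its electrophile. It ended at 91.8 % reacted, with 22 % of its nucleophile still free.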